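The ketone carbon C1 and the oxygen-bearing carbons C2', C4' and C6' of the trihydroxyphenyl ring (ring A) carry oxygen on every second carbon, the signature of a folded tetraketide. The route therefore disconnects the C1–C1' bond and, behind it, the ring bond C1'–C2'. In one operation the terminal carbanion of the trianion of methyl 3,5-dioxohexanoate is acylated by methyl 11-(2-hydroxyphenyl)undecanoate. The open-chain 3,5,7-trioxo ester so formed then folds by biomimetic Claisen cyclisation into ring A. The precursor contains no phloroglucinol: an acyclic triketide supplies all six ring carbons and the three ring oxygens. The arylalkanoate arises from one B-alkyl Suzuki–Miyaura coupling, without protecting groups.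

Key step: step 2

Remark on the chemistry: methyl 3,5-dioxohexanoate is taken as a purchasable compound. The target has no stereocentre and no double-bond geometry, so no stereocontrol is needed. Locants: C1–C11 is the chain of the target (C1 the ketone), C1'–C6' is ring A, and ring B is the 2-hydroxyphenyl ring.

Step 1
Reactants: 1 methyl undec-10-enoate; 2 9-borabicyclo[3.3.1]nonane (9-BBN); 3 2-iodophenol
Product: 5 methyl 11-(2-hydroxyphenyl)undecanoate, via B-alkyl-9-BBN borane 4 (not isolated)
Conditions: 1, 9-BBN (1.1 equiv), THF, 0 °C to rt; then 3, PdCl2(dppf) (3 mol %), K2CO3 (3 equiv), DMF, 50 °C; aq NH4Cl work-up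
Reagents that add atoms: none
Why: Anti-Markovnikov hydroboration places boron on the terminal carbon, and the B-alkyl Suzuki–Miyaura coupling (oxidative addition of the aryl iodide to zerovalent palladium, base-assisted transmetalation, reductive elimination) joins C11 to ring B, with K2CO3 in DMF mild enough to spare the methyl ester while the free phenol rides along as its phenoxide.

Step 2
Reactants: 5 methyl 11-(2-hydroxyphenyl)undecanoate; 6 methyl 3,5-dioxohexanoate
Product: 9 11-(2-hydroxyphenyl)-1-(2,4,6-trihydroxyphenyl)undecan-1-one, via trilithium trianion 7 (not isolated), via tetraketide methyl ester 8 (not isolated)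
Conditions: 6 (3 equiv), LiN(iPr)2 (9 equiv), THF, argon, −78 to 0 °C; 5 in THF, 0 °C to rt; then 2 M aq KOH, MeOH, rt; then 2 M HCl, 0 °C
Reagents that add atoms: none
Why: LiN(iPr)2 strips the C2, C4 and C6 protons of 6, and the last-formed, least delocalised C6 carbanion of trianion 7 adds to the ester carbonyl of 5 and expels methoxide, which forges the bond between ketone carbon C1 and the future ring carbon C1' and leaves tetraketide 8 as its polyenolate (the phenol of 5 and the acidic C6 methylene of 8 each consume one sacrificial equivalent of 7). In aqueous KOH carbon C6 of 8, now flanked by the C5 and C7 ketones, attacks the C1 methyl ester, methoxide leaves, and the 2-acylcyclohexane-1,3,5-trione tautomerises to the phloroglucinol, the same starter-plus-three-acetates folding that chalcone-synthase-type polyketide synthases use for acylphloroglucinols. The closest known reaction types are the terminal acylation of poly-beta-carbonyl polyanions by esters (crossed Claisen condensation) and the strong-base Claisen cyclisation of 3,5,7-trioxoalkanoate esters to 2,4,6-trihydroxyphenyl ketones. Ring A closes in a 6-(enolexo)-exo-trig Dieckmann-type mode through the C6=C7 enolate; no stereocentre is formed. Two selectivities are needed: acylation at C6 and not at C2 or C4, secured by the reactivity order of the polyanion, and Claisen (C6 to C1) over aldol (C2 to C7) folding, which would give a 6-alkylresorcylate. The latter is secured by strong base, which keeps all three ketones enolised so that the ester is the only carbonyl able to accept a nucleophile and lose a leaving group, and by the irreversible aromatisation to the phenoxide.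

Compound list
1 | methyl undec-10-enoate | C=CCCCCCCCCC(=O)OC | starting material
2 | 9-borabicyclo[3.3.1]nonane (9-BBN) | B1C2CCCC1CCC2 | starting material
3 | 2-iodophenol | Oc1ccccc1I | starting material
4 | methyl 11-(9-borabicyclo[3.3.1]nonan-9-yl)undecanoate | COC(=O)CCCCCCCCCCB1C2CCCC1CCC2 | intermediate
5 | methyl 11-(2-hydroxyphenyl)undecanoate | COC(=O)CCCCCCCCCCc1ccccc1O | intermediate
6 | methyl 3,5-dioxohexanoate | CC(=O)CC(=O)CC(=O)OC | starting material
7 | trilithium trianion (tris-enolate) of methyl 3,5-dioxohexanoate | [Li+].[Li+].[Li+].C=C([O-])C=C([O-])C=C([O-])OC | intermediate
8 | methyl 17-(2-hydroxyphenyl)-3,5,7-trioxoheptadecanoate (drawn as the triketo tautomer) | COC(=O)CC(=O)CC(=O)CC(=O)CCCCCCCCCCc1ccccc1O | intermediate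
9 | 11-(2-hydroxyphenyl)-1-(2,4,6-trihydroxyphenyl)undecan-1-one | O=C(CCCCCCCCCCc1ccccc1O)c1c(O)cc(O)cc1O | target

Total step count: 2
Longest linear sequence: 2 (1 to 5 to 9)

Steps most likely to fail (the route has only two steps, so both are ranked, riskiest first)

1. Step 2.
- **What may go wrong:** The strongly basic trianion may enolise the aliphatic ester by proton transfer instead of acylating it, which stalls the union. The tetraketide may also fold in the aldol mode, or lactonise to a pyrone on acidification, instead of closing in the Claisen mode.
- **Fallback (sets out from 5, returns at 9):** Ring A is bought instead of built. Saponification of 5 (LiOH, THF–H2O, rt) should give 11-(2-hydroxyphenyl)undecanoic acid F1. This acid is heated with an excess of anhydrous phloroglucinol (benzene-1,3,5-triol, Oc1cc(O)cc(O)c1) in BF3·OEt2 at about 80 °C.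
- **Why it should work:** Friedel–Crafts C-acylation of the threefold-activated, symmetric arene forms the same C1–C1' bond by electrophilic aromatic substitution and should give 9 directly. The far less nucleophilic ring B should stay untouched.

2. Step 1.
- **What may go wrong:** Oxidative addition into the electron-rich iodophenoxide may be slow. Protodeboronation of the borane, or beta-hydride elimination with chain isomerisation at the alkylpalladium stage, could then compete. Partial saponification of the methyl ester is a further risk.
- **Fallback (sets out from 1, returns at 5):** Olefination replaces cross-coupling. Ozonolysis of 1 (O3, CH2Cl2, −78 °C; Me2S) should give methyl 10-oxodecanoate F2. A Wittig reaction with the ylide from purchased (2-hydroxybenzyl)triphenylphosphonium bromide (LiN(SiMe3)2, 2 equiv, THF, 0 °C) should give methyl 11-(2-hydroxyphenyl)undec-10-enoate F3 as an E/Z mixture. Hydrogenation (H2, Pd on carbon, EtOAc, rt) erases the alkene geometry and should give 5.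

Further compounds
F1 | step 2 | 11-(2-hydroxyphenyl)undecanoic acid | OC(=O)CCCCCCCCCCc1ccccc1O
F2 | step 1 | methyl 10-oxodecanoate | COC(=O)CCCCCCCCC=O
F3 | step 1 | methyl 11-(2-hydroxyphenyl)undec-10-enoate (E/Z mixture) | COC(=O)CCCCCCCCC=Cc1ccccc1O
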